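The eleven-membered ring is never cyclised; it is released from a fused bicycle. A temporary C1–C7 bond turns C7–C8–C9–C10–C11–C1 into a dimedone-derived six-membered ring fused to the seven-membered ring C1–C2–C3–C4–C5–C6–C7, and leaves C15 on C1 in a 1,3-relationship to the C7 oxygen. Base-induced heterolysis of C1–C7 in a bicyclo[5.4.0]undec-4-ene carrying a tertiary C7 hydroxyl, a C15 tosylate and a C11 silyl ether then gives, in one operation, the C1=C15 methylene, the C7 ketone and the macrocycle with its ring-cis C4=C5 enoate, whose geometry the seven-membered ring fixed earlier. C11 is set by desymmetrising reduction, C7 after the fragmentation.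

Key step: step 12

Numbering used: C1 is the ring carbon bearing the exocyclic methylene C15; then C2 and C3 (CH2), C4=C5 (carboxyl C14 on C5), C6 (CH2), C7 (angelate), C8 (CH2), C9 (CMe2), C10 (CH2) and C11 (carbinol), bonded back to C1. The target is (7S,11S); the C4=C5 bond is ring-cis (formally E).

Assumption: the C1 and C7 configurations drawn for 8–18 are those expected from steps 5 and 8; any epimers take the same steps and converge on 19, where both centres become trigonal.

Design of the precursor:
- O11 is a TIPS ether. It should not migrate to the O7 alkoxide, and a free O11 alkoxide would cut C1–C11 instead.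
- O15 stays a TBS ether until the bicycle exists and is sulfonylated only then. A sulfonate present in step 8 would let the first C7 alkoxide open the six-membered ring.
- The acid is a 2-(trimethylsilyl)ethyl (TMSE) ester, so one fluoride treatment ends the synthesis.

Step 1
Reactants: 1 dimedone; 2 acrolein
Product: 3 3-(4,4-dimethyl-2,6-dioxocyclohexyl)propanal (rests largely as its cyclic enol hemiacetal)
Conditions: H2O, rt
Reagents that add atoms: none
Why: Michael addition of the acidic 1,3-dione to the enal needs no added base in water, and the mono-adduct is drained into its cyclic hemiacetal, which should suppress a second addition.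

Step 2
Reactants: 3 3-(4,4-dimethyl-2,6-dioxocyclohexyl)propanal
Product: 4 2-(but-3-en-1-yl)-5,5-dimethylcyclohexane-1,3-dione
Conditions: Ph3PCH3Br (3.2 equiv), KOtBu (3.1 equiv), THF, 0 °C → rt; then 1 M HCl
Reagents that add atoms: methyltriphenylphosphonium bromide, C[P+](c1ccccc1)(c1ccccc1)c1ccccc1.[Br-]
Why: Wittig methylenation run as for a lactol, in which the first equivalent of base turns the dione into its unreactive enolate and so opens the hemiacetal, leaving the aldehyde as the only electrophile for the ylide.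

Step 3
Reactants: 4 2-(but-3-en-1-yl)-5,5-dimethylcyclohexane-1,3-dione; 5 formaldehyde
Product: 6 2-(but-3-en-1-yl)-2-(hydroxymethyl)-5,5-dimethylcyclohexane-1,3-dione
Conditions: 37% aq. CH2O (4 equiv), Et3N (5 mol%), THF, rt; used crude
Reagents that add atoms: none
Why: Aldol hydroxymethylation at C1, the only nucleophilic carbon of the 2-alkyl-1,3-dione, builds the quaternary centre, and near-neutral handling avoids the retro-aldol loss of formaldehyde.

Step 4
Reactants: 6 2-(but-3-en-1-yl)-2-(hydroxymethyl)-5,5-dimethylcyclohexane-1,3-dione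
Product: 7 2-(but-3-en-1-yl)-2-{[(tert-butyldimethylsilyl)oxy]methyl}-5,5-dimethylcyclohexane-1,3-dione
Conditions: TBSCl, imidazole, DMF, 0 °C → rt
Reagents that add atoms: tert-butyldimethylsilyl chloride (TBSCl), CC(C)(C)[Si](C)(C)Cl
Why: Imidazole-mediated O-silylation of the primary alcohol closes the retro-aldol exit and masks O15 until the bicycle has been built.

Step 5
Reactants: 7 2-(but-3-en-1-yl)-2-{[(tert-butyldimethylsilyl)oxy]methyl}-5,5-dimethylcyclohexane-1,3-dione
Product: 8 (2S,3S)-2-(but-3-en-1-yl)-2-{[(tert-butyldimethylsilyl)oxy]methyl}-3-hydroxy-5,5-dimethylcyclohexan-1-one (C11 hydroxyl cis to the CH2OTBS arm; C1 S and C11 S in the numbering used here)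
Conditions: (R)-Me-CBS oxazaborolidine (C18H20BNO, 0.3 equiv), catecholborane (1.3 equiv), toluene, −78 → −30 °C; then MeOH, aq. NaHCO3
Reagents that add atoms: none
Why: Corey–Bakshi–Shibata reduction desymmetrises the dione: the oxazaborolidine binds the carbonyl lone pair anti to quaternary C1 and delivers hydride to give the 11S carbinol under catalyst control, the choice of carbonyl (hydride anti to the bulkier CH2OTBS arm) sets the transient C1 centre, and catecholborane leaves the terminal alkene alone at this temperature.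

Step 6
Reactants: 8 (2S,3S)-2-(but-3-en-1-yl)-2-{[(tert-butyldimethylsilyl)oxy]methyl}-3-hydroxy-5,5-dimethylcyclohexan-1-one
Product: 9 (2S,3S)-2-(but-3-en-1-yl)-2-{[(tert-butyldimethylsilyl)oxy]methyl}-5,5-dimethyl-3-[(triisopropylsilyl)oxy]cyclohexan-1-one
Conditions: TIPSOTf, 2,6-lutidine, CH2Cl2, −78 → 0 °C
Reagents that add atoms: triisopropylsilyl trifluoromethanesulfonate (TIPSOTf), CC(C)[Si](OS(=O)(=O)C(F)(F)F)(C(C)C)C(C)C
Why: Silyl triflate silylation with a hindered pyridine base protects the crowded secondary alcohol without exposing the β-hydroxy ketone to alkoxide, which would open it by retro-aldol cleavage.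

Step 7
Reactants: 10 2-(bromomethyl)acrylic acid; 11 2-(trimethylsilyl)ethanol
Product: 12 2-(trimethylsilyl)ethyl 2-(bromomethyl)prop-2-enoate
Conditions: DCC, 4-(dimethylamino)pyridine (5 mol%), CH2Cl2, 0 °C → rt
Reagents that add atoms: none
Why: Steglich esterification at 0 °C with only catalytic nucleophilic amine forms the ester while sparing the allylic bromide.

Step 8
Reactants: 9 (2S,3S)-2-(but-3-en-1-yl)-2-{[(tert-butyldimethylsilyl)oxy]methyl}-5,5-dimethyl-3-[(triisopropylsilyl)oxy]cyclohexan-1-one; 12 2-(trimethylsilyl)ethyl 2-(bromomethyl)prop-2-enoate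
Product: 14 2-(trimethylsilyl)ethyl 2-{[(1R,2S,3S)-2-(but-3-en-1-yl)-2-{[(tert-butyldimethylsilyl)oxy]methyl}-1-hydroxy-5,5-dimethyl-3-[(triisopropylsilyl)oxy]cyclohexyl]methyl}prop-2-enoate (C7 hydroxyl anti to the CH2OTBS arm; new arm trans to the butenyl arm), via allylzinc bromide 13 (not isolated)
Conditions: Zn dust (4 equiv), 12 (3 equiv), THF/sat. aq. NH4Cl 3:1, 0 °C → rt
Reagents that add atoms: none
Why: Barbier-type zinc allylation with a 2-(alkoxycarbonyl)allyl reagent adds to the C7 ketone from the equatorial face, anti to the axial C9 methyl, which sets C7 under substrate control, and the aqueous medium protonates the alkoxide at once so that it should not close onto its own ester to the α-methylene lactone.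

Step 9
Reactants: 14 2-(trimethylsilyl)ethyl 2-{[(1R,2S,3S)-2-(but-3-en-1-yl)-2-{[(tert-butyldimethylsilyl)oxy]methyl}-1-hydroxy-5,5-dimethyl-3-[(triisopropylsilyl)oxy]cyclohexyl]methyl}prop-2-enoate
Product: 15 2-(trimethylsilyl)ethyl (1S,7R,11S)-1-{[(tert-butyldimethylsilyl)oxy]methyl}-7-hydroxy-9,9-dimethyl-11-[(triisopropylsilyl)oxy]bicyclo[5.4.0]undec-4-ene-5-carboxylate (trans-fused)
Conditions: second-generation Hoveyda–Grubbs catalyst [RuCl2(H2IMes)(=CH-C6H4-2-OiPr)] (5 mol%), toluene (0.005 M), 60 °C
Reagents that add atoms: none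
Why: Ring-closing metathesis of the terminal alkene with the 2-substituted acrylate closes the seven-membered ring, which can hold the trisubstituted C4=C5 bond only in the ring-cis geometry, and once closed the ester can no longer lactonise because that would require a bridgehead alkene.

Step 10
Reactants: 15 2-(trimethylsilyl)ethyl (1S,7R,11S)-1-{[(tert-butyldimethylsilyl)oxy]methyl}-7-hydroxy-9,9-dimethyl-11-[(triisopropylsilyl)oxy]bicyclo[5.4.0]undec-4-ene-5-carboxylate
Product: 16 2-(trimethylsilyl)ethyl (1S,7R,11S)-7-hydroxy-1-(hydroxymethyl)-9,9-dimethyl-11-[(triisopropylsilyl)oxy]bicyclo[5.4.0]undec-4-ene-5-carboxylate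
Conditions: camphor-10-sulfonic acid (0.2 equiv), MeOH/CH2Cl2 1:1, 0 °C → rt
Reagents that add atoms: none
Why: Acid-catalysed methanolysis removes the primary TBS ether far faster than the secondary TIPS ether, and the tertiary alcohol and the TMSE ester are inert to it.

Step 11
Reactants: 16 2-(trimethylsilyl)ethyl (1S,7R,11S)-7-hydroxy-1-(hydroxymethyl)-9,9-dimethyl-11-[(triisopropylsilyl)oxy]bicyclo[5.4.0]undec-4-ene-5-carboxylate
Product: 17 2-(trimethylsilyl)ethyl (1S,7R,11S)-7-hydroxy-9,9-dimethyl-1-{[(4-methylbenzenesulfonyl)oxy]methyl}-11-[(triisopropylsilyl)oxy]bicyclo[5.4.0]undec-4-ene-5-carboxylate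
Conditions: TsCl (1.5 equiv), Et3N, Me3N·HCl (10 mol%), CH2Cl2, 0 °C → rt
Reagents that add atoms: p-toluenesulfonyl chloride (TsCl), Cc1ccc(cc1)S(=O)(=O)Cl
Why: Amine-catalysed sulfonylation reaches the neopentyl primary hydroxyl, while the tertiary C7 hydroxyl cannot be tosylated and the weak amine base cannot trigger fragmentation.

Step 12
Reactants: 17 2-(trimethylsilyl)ethyl (1S,7R,11S)-7-hydroxy-9,9-dimethyl-1-{[(4-methylbenzenesulfonyl)oxy]methyl}-11-[(triisopropylsilyl)oxy]bicyclo[5.4.0]undec-4-ene-5-carboxylate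
Product: 19 2-(trimethylsilyl)ethyl (4E,11S)-9,9-dimethyl-1-methylidene-7-oxo-11-[(triisopropylsilyl)oxy]cycloundec-4-ene-5-carboxylate (ring-cis C4=C5), via potassium C7-alkoxide 18 (not isolated)
Conditions: KOtBu (1.05 equiv), THF, −20 °C → rt, short contact; then pH 7 phosphate buffer
Reagents that add atoms: none
Why: KOtBu turns the tertiary C7 hydroxyl into alkoxide 18, whose oxygen lone pair pushes into the C1–C7 σ bond while that bond, rotated antiperiplanar to the C15–OTs bond, expels tosylate, so that C7=O, C1=C15 and the opened ring arise in one concerted heterolytic event. The closest known reaction type is the Grob (Wharton) fragmentation of cyclic 1,3-diol monosulfonates to medium-ring olefinic ketones. The eleven-membered ring is not closed by a cyclisation but appears when the bond shared by the six- and seven-membered rings is cut, so no ring-closure mode has to be met. No stereocentre is created: C1 and C7 become trigonal, C11 is a spectator, and the ring-cis C4=C5 geometry is inherited from the seven-membered ring. The step needs O7 to be the only donor and C–C cleavage to beat 4-exo displacement, which the substrate secures because O11 is locked as a non-migrating TIPS ether, the tosylate sits on a neopentyl carbon held anti to O7 in the trans-fused chair, and attack of O7 on the ester would demand a bridgehead alkene. It also needs the β,γ-unsaturated ketone to survive, which one equivalent of base, low temperature and a buffered quench should secure, since the tosylate left behind is not basic.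

Step 13
Reactants: 19 2-(trimethylsilyl)ethyl (4E,11S)-9,9-dimethyl-1-methylidene-7-oxo-11-[(triisopropylsilyl)oxy]cycloundec-4-ene-5-carboxylate
Product: 20 2-(trimethylsilyl)ethyl (4E,7S,11S)-7-hydroxy-9,9-dimethyl-1-methylidene-11-[(triisopropylsilyl)oxy]cycloundec-4-ene-5-carboxylate
Conditions: S-selective ketoreductase (chosen from a commercial panel), NADP+ (cat.), i-PrOH (10 vol%), DMSO (5 vol%), pH 7.0 phosphate buffer, 30 °C
Reagents that add atoms: none
Why: Enzymatic carbonyl reduction with isopropanol-driven cofactor recycling sets C7 as S under catalyst control, because the two flanks of the ketone (C6 next to the enoate, neopentyl C8) differ strongly in shape and polarity, and the neutral medium should not conjugate the β,γ-unsaturated ketone.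

Step 14
Reactants: 20 2-(trimethylsilyl)ethyl (4E,7S,11S)-7-hydroxy-9,9-dimethyl-1-methylidene-11-[(triisopropylsilyl)oxy]cycloundec-4-ene-5-carboxylate; 21 angelic acid
Product: 23 2-(trimethylsilyl)ethyl (4E,7S,11S)-9,9-dimethyl-7-{[(2Z)-2-methylbut-2-enoyl]oxy}-1-methylidene-11-[(triisopropylsilyl)oxy]cycloundec-4-ene-5-carboxylate, via angeloyl 2,4,6-trichlorobenzoyl mixed anhydride 22 (not isolated)
Conditions: 21 (3 equiv), 2,4,6-Cl3C6H2COCl (3 equiv), Et3N (6 equiv), toluene, rt; then 20, 75 °C
Reagents that add atoms: none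
Why: Yamaguchi-type acylation through the mixed anhydride without a nucleophilic catalyst is the established way to make angelates without Z-to-E isomerisation to the tiglate, and the shielded trichlorobenzoyl carbonyl directs the alcohol to the angeloyl carbon with retention at C7.

Step 15
Reactants: 23 2-(trimethylsilyl)ethyl (4E,7S,11S)-9,9-dimethyl-7-{[(2Z)-2-methylbut-2-enoyl]oxy}-1-methylidene-11-[(triisopropylsilyl)oxy]cycloundec-4-ene-5-carboxylate
Product: 24 (4E,7S,11S)-11-hydroxy-9,9-dimethyl-7-{[(2Z)-2-methylbut-2-enoyl]oxy}-1-methylidenecycloundec-4-ene-5-carboxylic acid (target CNP0263820.1)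
Conditions: Bu4NF (4 equiv), THF, 0 °C → rt; then aq. NH4Cl, pH 4
Reagents that add atoms: none
Why: Fluoride-induced desilylation cleaves the TMSE ester by β-elimination (ethylene and the carboxylate) and the TIPS ether by Si–O cleavage in one operation, and neither the angelate, the olefins nor the two stereocentres are involved.

Compound list
1 | dimedone (5,5-dimethylcyclohexane-1,3-dione) | CC1(C)CC(=O)CC(=O)C1 | starting material
2 | acrolein | C=CC=O | starting material
3 | 3-(4,4-dimethyl-2,6-dioxocyclohexyl)propanal | O=CCCC1C(=O)CC(C)(C)CC1=O | intermediate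
4 | 2-(but-3-en-1-yl)-5,5-dimethylcyclohexane-1,3-dione | C=CCCC1C(=O)CC(C)(C)CC1=O | intermediate
5 | formaldehyde | C=O | starting material
6 | 2-(but-3-en-1-yl)-2-(hydroxymethyl)-5,5-dimethylcyclohexane-1,3-dione | C=CCCC1(CO)C(=O)CC(C)(C)CC1=O | intermediate
7 | 2-(but-3-en-1-yl)-2-{[(tert-butyldimethylsilyl)oxy]methyl}-5,5-dimethylcyclohexane-1,3-dione | C=CCCC1(CO[Si](C)(C)C(C)(C)C)C(=O)CC(C)(C)CC1=O | intermediate
8 | (2S,3S)-2-(but-3-en-1-yl)-2-{[(tert-butyldimethylsilyl)oxy]methyl}-3-hydroxy-5,5-dimethylcyclohexan-1-one | C=CCC[C@@]1(CO[Si](C)(C)C(C)(C)C)C(=O)CC(C)(C)C[C@@H]1O | intermediate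
9 | (2S,3S)-2-(but-3-en-1-yl)-2-{[(tert-butyldimethylsilyl)oxy]methyl}-5,5-dimethyl-3-[(triisopropylsilyl)oxy]cyclohexan-1-one | C=CCC[C@@]1(CO[Si](C)(C)C(C)(C)C)C(=O)CC(C)(C)C[C@@H]1O[Si](C(C)C)(C(C)C)C(C)C | intermediate
10 | 2-(bromomethyl)acrylic acid | C=C(CBr)C(=O)O | starting material
11 | 2-(trimethylsilyl)ethanol | C[Si](C)(C)CCO | starting material
12 | 2-(trimethylsilyl)ethyl 2-(bromomethyl)prop-2-enoate | C=C(CBr)C(=O)OCC[Si](C)(C)C | intermediate
13 | {2-[(2-(trimethylsilyl)ethoxy)carbonyl]allyl}zinc bromide | C=C(C[Zn]Br)C(=O)OCC[Si](C)(C)C | intermediate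
14 | 2-(trimethylsilyl)ethyl 2-{[(1R,2S,3S)-2-(but-3-en-1-yl)-2-{[(tert-butyldimethylsilyl)oxy]methyl}-1-hydroxy-5,5-dimethyl-3-[(triisopropylsilyl)oxy]cyclohexyl]methyl}prop-2-enoate | C=CCC[C@@]1(CO[Si](C)(C)C(C)(C)C)[C@](O)(CC(=C)C(=O)OCC[Si](C)(C)C)CC(C)(C)C[C@@H]1O[Si](C(C)C)(C(C)C)C(C)C | intermediate
15 | 2-(trimethylsilyl)ethyl (1S,7R,11S)-1-{[(tert-butyldimethylsilyl)oxy]methyl}-7-hydroxy-9,9-dimethyl-11-[(triisopropylsilyl)oxy]bicyclo[5.4.0]undec-4-ene-5-carboxylate | CC(C)(C)[Si](C)(C)OC[C@@]12CC/C=C(/C(=O)OCC[Si](C)(C)C)C[C@]2(O)CC(C)(C)C[C@@H]1O[Si](C(C)C)(C(C)C)C(C)C | intermediate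
16 | 2-(trimethylsilyl)ethyl (1S,7R,11S)-7-hydroxy-1-(hydroxymethyl)-9,9-dimethyl-11-[(triisopropylsilyl)oxy]bicyclo[5.4.0]undec-4-ene-5-carboxylate | OC[C@@]12CC/C=C(/C(=O)OCC[Si](C)(C)C)C[C@]2(O)CC(C)(C)C[C@@H]1O[Si](C(C)C)(C(C)C)C(C)C | intermediate
17 | 2-(trimethylsilyl)ethyl (1S,7R,11S)-7-hydroxy-9,9-dimethyl-1-{[(4-methylbenzenesulfonyl)oxy]methyl}-11-[(triisopropylsilyl)oxy]bicyclo[5.4.0]undec-4-ene-5-carboxylate | Cc1ccc(cc1)S(=O)(=O)OC[C@@]12CC/C=C(/C(=O)OCC[Si](C)(C)C)C[C@]2(O)CC(C)(C)C[C@@H]1O[Si](C(C)C)(C(C)C)C(C)C | intermediate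
18 | potassium C7-alkoxide of 17 | Cc1ccc(cc1)S(=O)(=O)OC[C@@]12CC/C=C(/C(=O)OCC[Si](C)(C)C)C[C@]2([O-])CC(C)(C)C[C@@H]1O[Si](C(C)C)(C(C)C)C(C)C.[K+] | intermediate
19 | 2-(trimethylsilyl)ethyl (4E,11S)-9,9-dimethyl-1-methylidene-7-oxo-11-[(triisopropylsilyl)oxy]cycloundec-4-ene-5-carboxylate | C=C1CC/C=C(/C(=O)OCC[Si](C)(C)C)CC(=O)CC(C)(C)C[C@@H]1O[Si](C(C)C)(C(C)C)C(C)C | intermediate
20 | 2-(trimethylsilyl)ethyl (4E,7S,11S)-7-hydroxy-9,9-dimethyl-1-methylidene-11-[(triisopropylsilyl)oxy]cycloundec-4-ene-5-carboxylate | C=C1CC/C=C(/C(=O)OCC[Si](C)(C)C)C[C@@H](O)CC(C)(C)C[C@@H]1O[Si](C(C)C)(C(C)C)C(C)C | intermediate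
21 | angelic acid ((2Z)-2-methylbut-2-enoic acid) | C/C=C(/C)C(=O)O | starting material
22 | (2Z)-2-methylbut-2-enoic 2,4,6-trichlorobenzoic anhydride | C/C=C(/C)C(=O)OC(=O)c1c(Cl)cc(Cl)cc1Cl | intermediate
23 | 2-(trimethylsilyl)ethyl (4E,7S,11S)-9,9-dimethyl-7-{[(2Z)-2-methylbut-2-enoyl]oxy}-1-methylidene-11-[(triisopropylsilyl)oxy]cycloundec-4-ene-5-carboxylate | C=C1CC/C=C(/C(=O)OCC[Si](C)(C)C)C[C@@H](OC(=O)/C(C)=C\C)CC(C)(C)C[C@@H]1O[Si](C(C)C)(C(C)C)C(C)C | intermediate
24 | (4E,7S,11S)-11-hydroxy-9,9-dimethyl-7-{[(2Z)-2-methylbut-2-enoyl]oxy}-1-methylidenecycloundec-4-ene-5-carboxylic acid | C=C1CC/C=C(/C(=O)O)C[C@@H](OC(=O)/C(C)=C\C)CC(C)(C)C[C@@H]1O | target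

Total step count: 15. Longest linear sequence: 14 steps (steps 1–6 and 8–15 from dimedone 1); step 7 is a one-step side branch.

Steps most likely to fail

Step 12. Once the C1–C7 bond has broken, residual alkoxide may deprotonate C6 of the product and move the C4=C5 bond into conjugation with the new C7 carbonyl, or start a transannular Michael addition. A long-lived alkoxide may also be diverted before it fragments. The fallback replaces the Brønsted base by a latent alkoxide. It sets out from 17: the tertiary hydroxyl is capped with TMSOTf and 2,6-lutidine in CH2Cl2 at −78 °C to give the C7 trimethylsilyl ether of the tosylate F3. One equivalent of Bu4NF in THF at −40 °C then releases the alkoxide, which fragments as it forms, so that no base stronger than fluoride is present in excess. The tertiary TMS ether is cleaved far faster than the TMSE ester or the TIPS ether. The fallback comes back to the route at 19.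

Step 8. Addition to the congested C7 carbonyl may be outrun by protonolysis of the allylzinc in the aqueous medium, or the new alkoxide may close onto its own ester with loss of 11. The fallback masks the alkoxide instead of protonating it. It sets out from 9: reagent 13 is preformed from 12 with Zn and LiCl in dry THF and added at 0 °C, and the zinc alkoxide is silylated in the same flask with TMSOTf and 2,6-lutidine to give the C7 trimethylsilyl ether of the adduct F1. Metathesis under the conditions of step 9 gives the C7 trimethylsilyl ether of the bicycle F2, in which lactonisation is geometrically excluded. The acid methanolysis of step 10 then removes the TMS ether and the primary TBS ether together, and the fallback comes back to the route at 16.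

Step 13. The enzyme may show poor facial selectivity at a ketone flanked by two methylene groups, or poor turnover with this bulky lipophilic substrate. The fallback is stereoconvergent. It sets out from 19: NaBH4 with CeCl3·7H2O in MeOH at −78 °C gives both C7 epimers, which are separated. The 7S epimer 20 goes on through step 14. The 7R alcohol F4 is esterified with angelic acid 21 under Mitsunobu conditions (PPh3, DIAD, toluene, 0 °C → rt), with inversion at C7, and comes back to the route at 23.

Further compounds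
F1 | step 8 | 2-(trimethylsilyl)ethyl 2-{[(1R,2S,3S)-2-(but-3-en-1-yl)-2-{[(tert-butyldimethylsilyl)oxy]methyl}-5,5-dimethyl-3-[(triisopropylsilyl)oxy]-1-[(trimethylsilyl)oxy]cyclohexyl]methyl}prop-2-enoate | C=CCC[C@@]1(CO[Si](C)(C)C(C)(C)C)[C@](O[Si](C)(C)C)(CC(=C)C(=O)OCC[Si](C)(C)C)CC(C)(C)C[C@@H]1O[Si](C(C)C)(C(C)C)C(C)C
F2 | step 8 | 2-(trimethylsilyl)ethyl (1S,7R,11S)-1-{[(tert-butyldimethylsilyl)oxy]methyl}-9,9-dimethyl-11-[(triisopropylsilyl)oxy]-7-[(trimethylsilyl)oxy]bicyclo[5.4.0]undec-4-ene-5-carboxylate | CC(C)(C)[Si](C)(C)OC[C@@]12CC/C=C(/C(=O)OCC[Si](C)(C)C)C[C@]2(O[Si](C)(C)C)CC(C)(C)C[C@@H]1O[Si](C(C)C)(C(C)C)C(C)C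
F3 | step 12 | 2-(trimethylsilyl)ethyl (1S,7R,11S)-9,9-dimethyl-1-{[(4-methylbenzenesulfonyl)oxy]methyl}-11-[(triisopropylsilyl)oxy]-7-[(trimethylsilyl)oxy]bicyclo[5.4.0]undec-4-ene-5-carboxylate | Cc1ccc(cc1)S(=O)(=O)OC[C@@]12CC/C=C(/C(=O)OCC[Si](C)(C)C)C[C@]2(O[Si](C)(C)C)CC(C)(C)C[C@@H]1O[Si](C(C)C)(C(C)C)C(C)C
F4 | step 13 | 2-(trimethylsilyl)ethyl (4E,7R,11S)-7-hydroxy-9,9-dimethyl-1-methylidene-11-[(triisopropylsilyl)oxy]cycloundec-4-ene-5-carboxylate | C=C1CC/C=C(/C(=O)OCC[Si](C)(C)C)C[C@H](O)CC(C)(C)C[C@@H]1O[Si](C(C)C)(C(C)C)C(C)C
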